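**Plan**

- Target: (12Z)-6α-acetoxylabda-12,14-diene-7β,8α-diol. Late cuts: C13–C14 and C12=C13 of the (Z)-diene (Stille coupling, α-iodo ylide Wittig), and the C6–O bond of the acetate, read as a Baeyer–Villiger-masked 6-acetyl group.
- Enabling feature: with acetyl on C6, ring B holds a β-hydroxy ketone (C7–OH next to C6–C=O, an aldol retron) and C5 is the β-carbon of an enone. The methyl-bearing quaternary C10 is a tertiary radical born from a C10=C20H2 alkene. One hydrogen-atom-transfer Giese/aldol cascade therefore cuts C5–C10 and C6–C7 and unravels rings A and B to an acyclic keto aldehyde.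
- Chain cuts: C1–C10 (B-alkyl Suzuki–Miyaura coupling) and C9–C10 (opening of a 2,3-epoxy alcohol by an alkenyl Grignard reagent).
- Forward order: C7–C9/C11–C12 epoxy alcohol, then C10/C20, then the C1–C6 arm. Ring A closes first (6-exo radical addition) and ring B second (aldol) in the same operation. Baeyer–Villiger oxidation and diene construction follow.
- Stereochemistry: C8 and C9 from Sharpless asymmetric epoxidation and invertive epoxide opening. C10, C5, C6 and C7 are relayed from C8/C9 through chair transition states of the cascade. C6–O comes from retentive Baeyer–Villiger migration, and 12Z from the α-iodo ylide and retentive Stille coupling.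

Key step: step 11

Remark: labdane atom numbers of the target (C1–C10 decalin, C11–C16 side chain, C17 on C8, C18/C19 on C4, C20 on C10; α is the face opposite to C20) are used for all compounds.

Step 1
Reactants: 1 3-(benzyloxy)propanal
Product: 2 ethyl (E)-5-(benzyloxy)-2-methylpent-2-enoate
Conditions: Ph3P=C(CH3)CO2Et, CH2Cl2, rt
Reagents that add atoms: ethyl 2-(triphenylphosphoranylidene)propanoate, CCOC(=O)C(C)=P(c1ccccc1)(c1ccccc1)c1ccccc1
Why: Wittig olefination with a stabilised ylide, which should give the (E)-trisubstituted enoate (C7, C8, C17 added to C9).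

Step 2
Reactants: 2 ethyl (E)-5-(benzyloxy)-2-methylpent-2-enoate
Product: 3 (E)-5-(benzyloxy)-2-methylpent-2-en-1-ol
Conditions: DIBAL-H (2.2 equiv), CH2Cl2, −78 °C
Reagents that add atoms: none
Why: 1,2-reduction of the enoate by the aluminium hydride should give the allylic alcohol without touching the alkene or the benzyl ether.

Step 3
Reactants: 3 (E)-5-(benzyloxy)-2-methylpent-2-en-1-ol
Product: 4 [(2R,3R)-3-[2-(benzyloxy)ethyl]-2-methyloxiran-2-yl]methanol
Conditions: Ti(OiPr)4 (cat.), D-(−)-diethyl tartrate (cat.), t-BuOOH, 4 Å molecular sieves, CH2Cl2, −20 °C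
Reagents that add atoms: tert-butyl hydroperoxide, CC(C)(C)OO
Why: Sharpless asymmetric epoxidation of an (E)-2-methyl allylic alcohol; the D-(−)-tartrate catalyst should deliver oxygen to the face that gives the (2R,3R)-epoxide, which fixes C8.

Step 4
Reactants: 4 [(2R,3R)-3-[2-(benzyloxy)ethyl]-2-methyloxiran-2-yl]methanol
Product: 5 (2S,3S)-3-[2-(benzyloxy)ethyl]-2-methyl-4-(trimethylsilyl)pent-4-ene-1,2-diol
Conditions: CH2=C(SiMe3)MgBr (from CH2=C(Br)SiMe3 and Mg), CuI (cat.), THF, −30 → 0 °C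
Reagents that add atoms: [1-(trimethylsilyl)vinyl]magnesium bromide, C=C([Mg]Br)[Si](C)(C)C
Why: Copper-catalysed Grignard opening of a 2,3-epoxy alcohol; the alkenyl group should attack the secondary epoxide carbon (C9) and not the quaternary one (C8), with inversion, which sets C9 and forms C9–C10.

Step 5
Reactants: 5 (2S,3S)-3-[2-(benzyloxy)ethyl]-2-methyl-4-(trimethylsilyl)pent-4-ene-1,2-diol
Product: 6 (2S,3S)-3-[2-(benzyloxy)ethyl]-2-methyl-1,2-bis(triethylsilyloxy)-4-(trimethylsilyl)pent-4-ene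
Conditions: Et3SiOTf (2.5 equiv), 2,6-lutidine, CH2Cl2, −78 → 0 °C
Reagents that add atoms: triethylsilyl trifluoromethanesulfonate, CC[Si](CC)(CC)OS(=O)(=O)C(F)(F)F
Why: Silyl triflate silylation should cap both the primary and the tertiary hydroxyl, which prevents iodoetherification in the next step.

Step 6
Reactants: 6 (2S,3S)-3-[2-(benzyloxy)ethyl]-2-methyl-1,2-bis(triethylsilyloxy)-4-(trimethylsilyl)pent-4-ene
Product: 7 (2S,3S)-3-[2-(benzyloxy)ethyl]-4-iodo-2-methyl-1,2-bis(triethylsilyloxy)pent-4-ene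
Conditions: NIS, MeCN/ClCH2CN (4:1), 0 °C → rt
Reagents that add atoms: N-iodosuccinimide, O=C1CCC(=O)N1I
Why: Ipso-iododesilylation of a 2-silyl-1-alkene should give the 2-iodo-1-alkene with the silyl ethers intact.

Step 7
Reactants: 8 2,2-dimethylpent-4-enal
Product: 9 (E)-5,5-dimethylocta-3,7-dien-2-one
Conditions: Ph3P=CHC(O)CH3, toluene, 90 °C
Reagents that add atoms: 1-(triphenylphosphoranylidene)propan-2-one, CC(=O)C=P(c1ccccc1)(c1ccccc1)c1ccccc1
Why: Wittig olefination of a non-enolisable aldehyde with a stabilised ylide should give the (E)-enone (C5=C6 and the acetyl group).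

Step 8
Reactants: 9 (E)-5,5-dimethylocta-3,7-dien-2-one
Product: 10 (E)-5,5-dimethylocta-3,7-dien-2-ol (racemic)
Conditions: NaBH4, CeCl3·7H2O, MeOH, 0 °C
Reagents that add atoms: none
Why: Luche 1,2-reduction masks the enone, which a borane would reduce, as an allylic alcohol; its stereocentre is erased again in step 10.

Step 9
Reactants: 10 (E)-5,5-dimethylocta-3,7-dien-2-ol (racemic); 7 (2S,3S)-3-[2-(benzyloxy)ethyl]-4-iodo-2-methyl-1,2-bis(triethylsilyloxy)pent-4-ene
Product: 12 (3E,10R,11S)-10-[2-(benzyloxy)ethyl]-5,5,11-trimethyl-9-methylidene-11,12-bis(triethylsilyloxy)dodec-3-en-2-ol (both C2 epimers), via alkylborane 11 (not isolated)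
Conditions: 9-BBN (2.2 equiv), THF, rt; then 7, Pd(dppf)Cl2 (cat.), AsPh3, Cs2CO3, DMF/H2O, rt
Reagents that add atoms: none
Why: 9-BBN should hydroborate only the terminal alkene (the hydroxyl is carried as its borinate), and B-alkyl Suzuki–Miyaura coupling with the 2-iodo-1-alkene should form C1–C10 and give the C10=C20H2 alkene.

Step 10
Reactants: 12 (3E,10R,11S)-10-[2-(benzyloxy)ethyl]-5,5,11-trimethyl-9-methylidene-11,12-bis(triethylsilyloxy)dodec-3-en-2-ol
Product: 13 (2S,3R,9E)-3-[2-(benzyloxy)ethyl]-2,8,8-trimethyl-4-methylidene-11-oxo-2-(triethylsilyloxy)dodec-9-enal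
Conditions: (COCl)2, DMSO, CH2Cl2, −78 → −30 °C; Et3N
Reagents that add atoms: none
Why: Swern oxidation should convert the allylic alcohol into the enone and, in the same operation, the primary triethylsilyl ether directly into the C7 aldehyde, while the tertiary silyl ether survives.

Step 11
Reactants: 13 (2S,3R,9E)-3-[2-(benzyloxy)ethyl]-2,8,8-trimethyl-4-methylidene-11-oxo-2-(triethylsilyloxy)dodec-9-enal
Product: 16 6α-acetyl-12-(benzyloxy)-8α-(triethylsilyloxy)-13,14,15,16-tetranorlabdan-7β-ol, via C10 radical 14 (not isolated), via ring A enolate 15 (not isolated)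
Conditions: Fe(acac)3 (30 mol%), PhSiH3 (2.5 equiv), EtOH/HOCH2CH2OH (5:1), 0.01 M, rt → 40 °C
Reagents that add atoms: none
Why: An iron hydride formed from Fe(acac)3 and PhSiH3 should transfer a hydrogen atom to C20 of the 1,1-disubstituted alkene; the tertiary C10 radical 14 then adds 6-exo-trig to C5 of the (E)-enone (ring A), the α-keto radical is reduced by divalent iron to enolate 15 (radical–polar crossover), and C6 adds to the C7 aldehyde in a 6-(enolexo)-exo-trig aldol closure (ring B). The closest known reaction type is the iron-catalysed hydrogen-atom-transfer Giese addition/aldol polycyclisation of alkenes that carry a tethered enone and a carbonyl acceptor. C10 and C5 should arise from a chair transition state with the new C20 methyl axial and both the C9 carbon and the enone arm equatorial (the C4 gem-dimethyl group penalises the alternatives), which gives the trans ring fusion; the radical face is chosen by C9 in a Felkin-type arrangement, with C9–H turned toward the incoming enone and the quaternary C8 anti to the forming bond. C6 and C7 should arise from a chair closure of ring B with acetyl and hydroxyl equatorial, C6 remaining epimerisable and the aldol addition reversible, while C8 and C9 are carried through unchanged. The step needs hydrogen-atom transfer to the alkene in preference to the enone and the aldehyde, which the preference of metal hydrides for electron-rich 1,1-disubstituted alkenes should secure. It also needs cyclisation to outrun reduction of the radical, which the gem-dimethyl group and high dilution favour.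

Step 12
Reactants: 16 6α-acetyl-12-(benzyloxy)-8α-(triethylsilyloxy)-13,14,15,16-tetranorlabdan-7β-ol
Product: 17 6α-acetoxy-12-(benzyloxy)-8α-(triethylsilyloxy)-13,14,15,16-tetranorlabdan-7β-ol
Conditions: mCPBA, Na2HPO4, CH2Cl2, 0 °C → rt
Reagents that add atoms: 3-chloroperoxybenzoic acid, OOC(=O)c1cccc(Cl)c1
Why: Baeyer–Villiger oxidation; the secondary C6 should migrate in preference to methyl and with retention, which turns the activating acetyl group into the 6α-acetate (no alkene is present at this stage).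

Step 13
Reactants: 17 6α-acetoxy-12-(benzyloxy)-8α-(triethylsilyloxy)-13,14,15,16-tetranorlabdan-7β-ol
Product: 18 6α-acetoxy-8α-(triethylsilyloxy)-13,14,15,16-tetranorlabdane-7β,12-diol
Conditions: H2 (1 atm), Pd/C, EtOAc, rt
Reagents that add atoms: none
Why: Hydrogenolysis of the benzyl ether on a substrate free of alkenes should leave the acetate and the silyl ether intact.

Step 14
Reactants: 18 6α-acetoxy-8α-(triethylsilyloxy)-13,14,15,16-tetranorlabdane-7β,12-diol
Product: 19 6α-acetoxy-7β-hydroxy-8α-(triethylsilyloxy)-13,14,15,16-tetranorlabdan-12-al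
Conditions: TEMPO (cat.), PhI(OAc)2, CH2Cl2, rt
Reagents that add atoms: none
Why: Oxoammonium oxidation should be selective for the primary C12 alcohol over the hindered secondary C7 alcohol; the silylated C8 oxygen cannot form a lactol.

Step 15
Reactants: 19 6α-acetoxy-7β-hydroxy-8α-(triethylsilyloxy)-13,14,15,16-tetranorlabdan-12-al
Product: 20 (12Z)-6α-acetoxy-13-iodo-8α-(triethylsilyloxy)-14,15-dinorlabd-12-en-7β-ol
Conditions: Ph3P=C(I)CH3 (from EtPPh3I, n-BuLi, I2, NaHMDS), THF, −78 → −20 °C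
Reagents that add atoms: (1-iodoethylidene)triphenylphosphorane, CC(I)=P(c1ccccc1)(c1ccccc1)c1ccccc1
Why: Wittig olefination with the α-iodo ylide should give the (Z)-2-iodoalkene (iodine cis to C11); the weakly basic ylide should not deprotonate the C7 hydroxyl.

Step 16
Reactants: 20 (12Z)-6α-acetoxy-13-iodo-8α-(triethylsilyloxy)-14,15-dinorlabd-12-en-7β-ol
Product: 21 (12Z)-6α-acetoxy-8α-(triethylsilyloxy)labda-12,14-dien-7β-ol
Conditions: Bu3SnCH=CH2, Pd2(dba)3 (cat.), AsPh3, CuI, NMP, rt
Reagents that add atoms: tributyl(vinyl)stannane, C=C[Sn](CCCC)(CCCC)CCCC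
Why: Stille coupling under neutral conditions should replace iodine by vinyl with retention of the alkene geometry, so the vinyl group ends cis to C11.

Step 17
Reactants: 21 (12Z)-6α-acetoxy-8α-(triethylsilyloxy)labda-12,14-dien-7β-ol
Product: 22 (12Z)-6α-acetoxylabda-12,14-diene-7β,8α-diol
Conditions: HF·pyridine, pyridine, THF, 0 °C → rt
Reagents that add atoms: none
Why: Buffered fluoride desilylation should free the tertiary C8 hydroxyl without acid-induced cyclisation onto the diene and without acetyl migration.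

**Compound list**

1 | 3-(benzyloxy)propanal | O=CCCOCc1ccccc1 | starting material
2 | ethyl (E)-5-(benzyloxy)-2-methylpent-2-enoate | CCOC(=O)/C(C)=C/CCOCc1ccccc1 | intermediate
3 | (E)-5-(benzyloxy)-2-methylpent-2-en-1-ol | OC/C(C)=C/CCOCc1ccccc1 | intermediate
4 | [(2R,3R)-3-[2-(benzyloxy)ethyl]-2-methyloxiran-2-yl]methanol | c1ccccc1COCC[C@H]1O[C@]1(C)CO | intermediate
5 | (2S,3S)-3-[2-(benzyloxy)ethyl]-2-methyl-4-(trimethylsilyl)pent-4-ene-1,2-diol | c1ccccc1COCC[C@H](C(=C)[Si](C)(C)C)[C@](C)(O)CO | intermediate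
6 | (2S,3S)-3-[2-(benzyloxy)ethyl]-2-methyl-1,2-bis(triethylsilyloxy)-4-(trimethylsilyl)pent-4-ene | c1ccccc1COCC[C@H](C(=C)[Si](C)(C)C)[C@](C)(O[Si](CC)(CC)CC)CO[Si](CC)(CC)CC | intermediate
7 | (2S,3S)-3-[2-(benzyloxy)ethyl]-4-iodo-2-methyl-1,2-bis(triethylsilyloxy)pent-4-ene | c1ccccc1COCC[C@H](C(=C)I)[C@](C)(O[Si](CC)(CC)CC)CO[Si](CC)(CC)CC | intermediate
8 | 2,2-dimethylpent-4-enal | C=CCC(C)(C)C=O | starting material
9 | (E)-5,5-dimethylocta-3,7-dien-2-one | CC(=O)/C=C/C(C)(C)CC=C | intermediate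
10 | (E)-5,5-dimethylocta-3,7-dien-2-ol (racemic) | CC(O)/C=C/C(C)(C)CC=C | intermediate
11 | 9-[(E)-7-(9-borabicyclo[3.3.1]nonan-9-yloxy)-4,4-dimethyloct-5-enyl]-9-borabicyclo[3.3.1]nonane (alkylborane, not isolated) | CC(OB1C2CCCC1CCC2)/C=C/C(C)(C)CCCB1C2CCCC1CCC2 | intermediate
12 | (3E,10R,11S)-10-[2-(benzyloxy)ethyl]-5,5,11-trimethyl-9-methylidene-11,12-bis(triethylsilyloxy)dodec-3-en-2-ol (both C2 epimers) | c1ccccc1COCC[C@H](C(=C)CCCC(C)(C)/C=C/C(C)O)[C@](C)(O[Si](CC)(CC)CC)CO[Si](CC)(CC)CC | intermediate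
13 | (2S,3R,9E)-3-[2-(benzyloxy)ethyl]-2,8,8-trimethyl-4-methylidene-11-oxo-2-(triethylsilyloxy)dodec-9-enal | c1ccccc1COCC[C@H](C(=C)CCCC(C)(C)/C=C/C(C)=O)[C@](C)(O[Si](CC)(CC)CC)C=O | intermediate
14 | tertiary C10 radical formed from 13 by hydrogen-atom addition to C20 (not isolated) | c1ccccc1COCC[C@H]([C](C)CCCC(C)(C)/C=C/C(C)=O)[C@](C)(O[Si](CC)(CC)CC)C=O | intermediate
15 | ring A enolate: C5–C10 bond formed, C6–C7 still open, C7 aldehyde (not isolated) | c1ccccc1COCC[C@H]([C@@]2(C)CCCC(C)(C)[C@@H]2C=C(C)[O-])[C@](C)(O[Si](CC)(CC)CC)C=O | intermediate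
16 | 6α-acetyl-12-(benzyloxy)-8α-(triethylsilyloxy)-13,14,15,16-tetranorlabdan-7β-ol (5S,6R,7S,8S,9R,10S) | c1ccccc1COCC[C@H]1[C@](C)(O[Si](CC)(CC)CC)[C@@H](O)[C@H](C(C)=O)[C@H]2C(C)(C)CCC[C@@]21C | intermediate
17 | 6α-acetoxy-12-(benzyloxy)-8α-(triethylsilyloxy)-13,14,15,16-tetranorlabdan-7β-ol | c1ccccc1COCC[C@H]1[C@](C)(O[Si](CC)(CC)CC)[C@@H](O)[C@H](OC(C)=O)[C@H]2C(C)(C)CCC[C@@]21C | intermediate
18 | 6α-acetoxy-8α-(triethylsilyloxy)-13,14,15,16-tetranorlabdane-7β,12-diol | OCC[C@H]1[C@](C)(O[Si](CC)(CC)CC)[C@@H](O)[C@H](OC(C)=O)[C@H]2C(C)(C)CCC[C@@]21C | intermediate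
19 | 6α-acetoxy-7β-hydroxy-8α-(triethylsilyloxy)-13,14,15,16-tetranorlabdan-12-al | O=CC[C@H]1[C@](C)(O[Si](CC)(CC)CC)[C@@H](O)[C@H](OC(C)=O)[C@H]2C(C)(C)CCC[C@@]21C | intermediate
20 | (12Z)-6α-acetoxy-13-iodo-8α-(triethylsilyloxy)-14,15-dinorlabd-12-en-7β-ol | I/C(C)=C\C[C@H]1[C@](C)(O[Si](CC)(CC)CC)[C@@H](O)[C@H](OC(C)=O)[C@H]2C(C)(C)CCC[C@@]21C | intermediate
21 | (12Z)-6α-acetoxy-8α-(triethylsilyloxy)labda-12,14-dien-7β-ol | C=C/C(C)=C\C[C@H]1[C@](C)(O[Si](CC)(CC)CC)[C@@H](O)[C@H](OC(C)=O)[C@H]2C(C)(C)CCC[C@@]21C | intermediate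
22 | (12Z)-6α-acetoxylabda-12,14-diene-7β,8α-diol (5S,6R,7S,8S,9R,10S) | C=C/C(C)=C\C[C@H]1[C@](C)(O)[C@@H](O)[C@H](OC(C)=O)[C@H]2C(C)(C)CCC[C@@]21C | target

**Step count and risks**

Total step count: 17. Longest linear sequence: 15 steps (steps 1–6 and 9–17).

Steps most likely to fail:

1. Step 11. The radical may add to the enone with poor facial selectivity with respect to C9, may be reduced before it cyclises, or the enolate may be protonated before ring B closes (or close to the axial C7 epimer). Fallback: the two bond formations are separated, setting out from 12 and returning at 16.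
   - Oxidation of only the allylic alcohol of 12 with MnO2 would give (3E,10R,11S)-10-[2-(benzyloxy)ethyl]-5,5,11-trimethyl-9-methylidene-11,12-bis(triethylsilyloxy)dodec-3-en-2-one F1.
   - Reductive hydrogen-atom-transfer Giese cyclisation (Fe(acac)3, PhSiH3, EtOH) would close ring A alone and give 1-[(1S,2S)-2-[(3R,4S)-1-(benzyloxy)-4-methyl-4,5-bis(triethylsilyloxy)pentan-3-yl]-2,6,6-trimethylcyclohexyl]propan-2-one F2, at which stage C10 epimers could be separated.
   - Swern oxidation of the primary silyl ether would give (2S,3R)-5-(benzyloxy)-2-methyl-3-[(1S,2S)-1,3,3-trimethyl-2-(2-oxopropyl)cyclohexyl]-2-(triethylsilyloxy)pentanal F3.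
   - An intramolecular aldol addition under equilibrating base (catalytic KOt-Bu, t-BuOH/THF, 0 °C) would close ring B to 16.

2. Step 4. The bulky α-silylvinyl nucleophile may open the trisubstituted epoxide sluggishly, at the wrong carbon, or after Payne rearrangement. Fallback: an alkyne is used as the C10/C20 unit, setting out from 4 and returning at 7.
   - Opening of 4 with the alkynylalane from lithium (trimethylsilyl)acetylide and Et2AlCl would give (2S,3R)-3-[2-(benzyloxy)ethyl]-2-methyl-5-(trimethylsilyl)pent-4-yne-1,2-diol F4.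
   - K2CO3 in MeOH would give (2S,3R)-3-[2-(benzyloxy)ethyl]-2-methylpent-4-yne-1,2-diol F5.
   - Markovnikov hydroiodination (NaI, Me3SiCl, H2O, MeCN) would give (2S,3S)-3-[2-(benzyloxy)ethyl]-4-iodo-2-methylpent-4-ene-1,2-diol F6.
   - Bis-silylation with Et3SiOTf and 2,6-lutidine would give 7.

3. Step 15. The α-iodo ylide olefination may lose Z-selectivity, and basic species may trigger acetyl migration from O6 to O7. Fallback: the trisubstituted alkene is built by two stereoretentive couplings, setting out from 19 and returning at 21.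
   - Ramirez olefination of 19 with preformed Ph3P=CBr2 would give 6α-acetoxy-13,13-dibromo-8α-(triethylsilyloxy)-14,15,16-trinorlabd-12-en-7β-ol F7.
   - Negishi methylation of the bromide trans to C11 (Me2Zn, Pd(DPEphos)Cl2) would give (12Z)-6α-acetoxy-13-bromo-8α-(triethylsilyloxy)-14,15-dinorlabd-12-en-7β-ol F8.
   - Stille coupling with tributyl(vinyl)stannane as in step 16 would give 21.

Further compounds
F1 | step 11 | (3E,10R,11S)-10-[2-(benzyloxy)ethyl]-5,5,11-trimethyl-9-methylidene-11,12-bis(triethylsilyloxy)dodec-3-en-2-one | c1ccccc1COCC[C@H](C(=C)CCCC(C)(C)/C=C/C(C)=O)[C@](C)(O[Si](CC)(CC)CC)CO[Si](CC)(CC)CC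
F2 | step 11 | 1-[(1S,2S)-2-[(3R,4S)-1-(benzyloxy)-4-methyl-4,5-bis(triethylsilyloxy)pentan-3-yl]-2,6,6-trimethylcyclohexyl]propan-2-one | c1ccccc1COCC[C@H]([C@@]2(C)CCCC(C)(C)[C@@H]2CC(C)=O)[C@](C)(O[Si](CC)(CC)CC)CO[Si](CC)(CC)CC
F3 | step 11 | (2S,3R)-5-(benzyloxy)-2-methyl-3-[(1S,2S)-1,3,3-trimethyl-2-(2-oxopropyl)cyclohexyl]-2-(triethylsilyloxy)pentanal | c1ccccc1COCC[C@H]([C@@]2(C)CCCC(C)(C)[C@@H]2CC(C)=O)[C@](C)(O[Si](CC)(CC)CC)C=O
F4 | step 4 | (2S,3R)-3-[2-(benzyloxy)ethyl]-2-methyl-5-(trimethylsilyl)pent-4-yne-1,2-diol | c1ccccc1COCC[C@H](C#C[Si](C)(C)C)[C@](C)(O)CO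
F5 | step 4 | (2S,3R)-3-[2-(benzyloxy)ethyl]-2-methylpent-4-yne-1,2-diol | c1ccccc1COCC[C@H](C#C)[C@](C)(O)CO
F6 | step 4 | (2S,3S)-3-[2-(benzyloxy)ethyl]-4-iodo-2-methylpent-4-ene-1,2-diol | c1ccccc1COCC[C@H](C(=C)I)[C@](C)(O)CO
F7 | step 15 | 6α-acetoxy-13,13-dibromo-8α-(triethylsilyloxy)-14,15,16-trinorlabd-12-en-7β-ol | BrC(Br)=CC[C@H]1[C@](C)(O[Si](CC)(CC)CC)[C@@H](O)[C@H](OC(C)=O)[C@H]2C(C)(C)CCC[C@@]21C
F8 | step 15 | (12Z)-6α-acetoxy-13-bromo-8α-(triethylsilyloxy)-14,15-dinorlabd-12-en-7β-ol | Br/C(C)=C\C[C@H]1[C@](C)(O[Si](CC)(CC)CC)[C@@H](O)[C@H](OC(C)=O)[C@H]2C(C)(C)CCC[C@@]21C
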